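**Plan**

Retrosynthesis: the pyrrole N-acetyl group and both indole N-tosyl groups come off first. The pyrrole is then cut at C4–C5, at N1–C2 and at C2–C3, and last the bond from the C4 carbon to its indole C3 is cut.
Enabling feature: C5 is the only pyrrole ring carbon that bears hydrogen, and it lies between N1 and the indolyl-substituted C4. It can therefore be the α-carbon of glycine and C4 an indol-3-yl ketone carbon, with the glycine carboxyl leaving as CO2 once C4–C5 exists.
Forward: both indole rings are bought. A Friedel–Crafts acylation links them through CH2–C=O (future C3 and C4), dimethyl oxalate adds C2 with its ester, a glycine ester adds N1 and C5, and the pyrrole, the only ring made, closes last at C4–C5.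
Stereochemistry: the target has no stereocentre. Only the Z geometry of the enaminone must be controlled, and its N–H···O=C hydrogen bond sets it under equilibrating conditions.

Key step: step 8

Remark: Ts (tosyl) = 4-methylphenylsulfonyl. The 2,4-dioxo ester is written as its chelated Z-enol, the tautomer expected to prevail, and it reacts as the dicarbonyl compound.

**Step 1**
Reactants: 1 5-bromoindole
Product: 2 5-bromo-1-tosylindole
Conditions: TsCl, 50% aq NaOH, Bu4NHSO4 (cat.), toluene, rt
Reagents that add atoms: 4-toluenesulfonyl chloride, Cc1ccc(cc1)S(=O)(=O)Cl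
Why: Phase-transfer N-sulfonylation of an indole: the indolide generated at the interface reacts with TsCl at nitrogen only, and the sulfonyl group later steers acylation to C3 and keeps the derived ketone electrophilic.

**Step 2**
Reactants: 3 5-bromoindole-3-acetic acid
Product: 4 2-(5-bromo-1-tosylindol-3-yl)acetic acid
Conditions: LiN(SiMe3)2 (2.1 equiv), THF, −78 to 0 °C; TsCl (1.05 equiv), −78 °C to rt; 1 M HCl
Reagents that add atoms: 4-toluenesulfonyl chloride, Cc1ccc(cc1)S(=O)(=O)Cl
Why: N-sulfonylation of a carboxylate–indolide dianion: the silylamide removes the CO2H and N–H protons without halogen–metal exchange at the aryl bromide, the much more nucleophilic indolide nitrogen takes the single equivalent of TsCl, and any mixed anhydride at the carboxylate is hydrolysed in the acidic work-up.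

**Step 3**
Reactants: 4 2-(5-bromo-1-tosylindol-3-yl)acetic acid
Product: 5 2-(5-bromo-1-tosylindol-3-yl)acetyl chloride
Conditions: (COCl)2, DMF (cat.), CH2Cl2, 0 °C to rt; evaporate, use crude
Reagents that add atoms: oxalyl chloride, ClC(=O)C(=O)Cl
Why: Acid chloride formation with oxalyl chloride under Vilsmeier-type DMF catalysis runs cold and without strong acid or base, so the N-sulfonylindole and the aryl bromide are left alone.

**Step 4**
Reactants: 5 2-(5-bromo-1-tosylindol-3-yl)acetyl chloride; 2 5-bromo-1-tosylindole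
Product: 6 1,2-bis(5-bromo-1-tosylindol-3-yl)ethanone
Conditions: AlCl3 (3 equiv), CH2Cl2, 0 °C to rt; ice/1 M HCl
Reagents that add atoms: none
Why: Friedel–Crafts acylation: 1-arylsulfonylindoles are acylated by acyl chloride–AlCl3 complexes selectively at C3, which is free only in 2, while the sulfonyl group in 5 destabilises the indol-3-ylmethyl cation and so holds back loss of CO from the acylium ion.

**Step 5**
Reactants: 6 1,2-bis(5-bromo-1-tosylindol-3-yl)ethanone; 7 dimethyl oxalate
Product: 8 methyl (Z)-3,4-bis(5-bromo-1-tosylindol-3-yl)-2-hydroxy-4-oxobut-2-enoate (enol form of the 2,4-dioxobutanoate)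
Conditions: LiN(SiMe3)2 (1.1 equiv), THF, −78 °C; 7 (1.5 equiv), −78 °C to rt; cold 1 M HCl
Reagents that add atoms: none
Why: Crossed Claisen condensation: the CH2 of 6, acidified by the ketone and the indole ring, is deprotonated completely by the non-nucleophilic amide, the non-enolisable oxalate acylates the enolate at carbon, and the methoxide released is consumed at once by the strongly acidic product, which drives the reaction and spares the sulfonamides.

**Step 6**
Reactants: 8 methyl (Z)-3,4-bis(5-bromo-1-tosylindol-3-yl)-2-hydroxy-4-oxobut-2-enoate; 9 tert-butyl glycinate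
Product: 10 methyl (Z)-3,4-bis(5-bromo-1-tosylindol-3-yl)-2-[(2-tert-butoxy-2-oxoethyl)amino]-4-oxobut-2-enoate
Conditions: 9 (1.3 equiv), AcOH (20 mol %), 4 Å MS, toluene, 70 °C
Reagents that add atoms: none
Why: Enaminone formation by amine–carbonyl condensation: the C2 carbonyl next to the ester is far more electrophilic than the C4 carbonyl, a donor-conjugated 3-acylindole ketone, so nitrogen ends up on C2, the reversible reaction settles on the Z isomer with its N–H···O=C4 hydrogen bond, and the tert-butyl ester is used because free glycine would merely be protonated to its insoluble zwitterion by the acidic enol.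

**Step 7**
Reactants: 10 methyl (Z)-3,4-bis(5-bromo-1-tosylindol-3-yl)-2-[(2-tert-butoxy-2-oxoethyl)amino]-4-oxobut-2-enoate
Product: 11 N-[(Z)-1-methoxycarbonyl-3-oxo-2,3-bis(5-bromo-1-tosylindol-3-yl)prop-1-enyl]glycine
Conditions: TFA/CH2Cl2 1:2, 0 °C to rt; evaporate with toluene
Reagents that add atoms: none
Why: Acidolysis of a tert-butyl ester by the E1 pathway: anhydrous TFA releases isobutene and the free acid, while the methyl ester, the sulfonamides and the push–pull enaminone, which needs water to hydrolyse, persist.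

**Step 8**
Reactants: 11 N-[(Z)-1-methoxycarbonyl-3-oxo-2,3-bis(5-bromo-1-tosylindol-3-yl)prop-1-enyl]glycine
Product: 14 methyl 1-acetyl-3,4-bis(5-bromo-1-tosylindol-3-yl)pyrrole-2-carboxylate, via münchnone 12 (not isolated), via bicyclic aldol adduct 13 (not isolated)
Conditions: Ac2O (neat, excess), 110 °C
Reagents that add atoms: acetic anhydride, CC(=O)OC(C)=O
Why: This is the Zav'yalov pyrrole synthesis, the known Ac2O cyclisation of glycine-derived enaminones, a relative of the Dakin–West reaction. Ac2O converts the acid of 11 into a mixed anhydride, which passes acetyl to the weakly nucleophilic nitrogen through a five-membered transition state, and a second activation lets the amide oxygen close on the carboxyl carbon (5-exo-trig) to give the 1,3-oxazolium-5-olate 12. The nucleophilic CH carbon of 12, the former glycine carbon, adds to the indol-3-yl ketone in a 5-(enolexo)-exo-trig aldol closure that forms pyrrole C4–C5 and gives 13. In 13 the oxazolonium ring opens to the N-acetyl group and the carboxyl carbon leaves as CO2 together with the tertiary oxygen, so the ring aromatises, C5 keeps only hydrogen, and the two transient sp3 centres vanish without leaving a stereocentre. The step needs the intramolecular addition to outrun intermolecular C-acetylation of 12 by Ac2O, and the Z geometry secures this by holding the glycine carbon next to the ketone, the only electrophile it can reach through a five-membered ring, since attack on the C2 ester would need a four-membered one. The ketone is electrophilic enough because the acylated, cationic nitrogen no longer feeds electron density into the enone and the N-tosyl group curbs donation from the indole.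

**Step 9**
Reactants: 14 methyl 1-acetyl-3,4-bis(5-bromo-1-tosylindol-3-yl)pyrrole-2-carboxylate
Product: 15 methyl 3,4-bis(5-bromo-1H-indol-3-yl)-1H-pyrrole-2-carboxylate (target)
Conditions: Cs2CO3 (6 equiv), dry THF/MeOH 2:1, rt to 40 °C; aq NH4Cl
Reagents that add atoms: none
Why: Carbonate-mediated methanolysis: methoxide, formed reversibly so that the carbonate itself is not consumed, cleaves the activated N-acylpyrrole first and then attacks sulfur of both N-tosyl groups, whose bromine-stabilised indolide leaving groups allow mild temperatures, and the methyl ester can only exchange with the solvent to give itself.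

**Compound list**

1 | 5-bromoindole | Brc1ccc2[nH]ccc2c1 | starting material
2 | 5-bromo-1-tosylindole | Cc1ccc(cc1)S(=O)(=O)n1ccc2cc(Br)ccc12 | intermediate
3 | 5-bromoindole-3-acetic acid | OC(=O)Cc1c[nH]c2ccc(Br)cc12 | starting material
4 | 2-(5-bromo-1-tosylindol-3-yl)acetic acid | OC(=O)Cc1cn(S(=O)(=O)c2ccc(C)cc2)c2ccc(Br)cc12 | intermediate
5 | 2-(5-bromo-1-tosylindol-3-yl)acetyl chloride | ClC(=O)Cc1cn(S(=O)(=O)c2ccc(C)cc2)c2ccc(Br)cc12 | intermediate
6 | 1,2-bis(5-bromo-1-tosylindol-3-yl)ethanone | O=C(Cc1cn(S(=O)(=O)c2ccc(C)cc2)c2ccc(Br)cc12)c1cn(S(=O)(=O)c2ccc(C)cc2)c2ccc(Br)cc12 | intermediate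
7 | dimethyl oxalate | COC(=O)C(=O)OC | starting material
8 | methyl (Z)-3,4-bis(5-bromo-1-tosylindol-3-yl)-2-hydroxy-4-oxobut-2-enoate (enol form of the 2,4-dioxobutanoate) | COC(=O)/C(O)=C(\c1cn(S(=O)(=O)c2ccc(C)cc2)c2ccc(Br)cc12)C(=O)c1cn(S(=O)(=O)c2ccc(C)cc2)c2ccc(Br)cc12 | intermediate
9 | tert-butyl glycinate | NCC(=O)OC(C)(C)C | starting material
10 | methyl (Z)-3,4-bis(5-bromo-1-tosylindol-3-yl)-2-[(2-tert-butoxy-2-oxoethyl)amino]-4-oxobut-2-enoate | COC(=O)/C(NCC(=O)OC(C)(C)C)=C(\c1cn(S(=O)(=O)c2ccc(C)cc2)c2ccc(Br)cc12)C(=O)c1cn(S(=O)(=O)c2ccc(C)cc2)c2ccc(Br)cc12 | intermediate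
11 | N-[(Z)-1-methoxycarbonyl-3-oxo-2,3-bis(5-bromo-1-tosylindol-3-yl)prop-1-enyl]glycine | COC(=O)/C(NCC(=O)O)=C(\c1cn(S(=O)(=O)c2ccc(C)cc2)c2ccc(Br)cc12)C(=O)c1cn(S(=O)(=O)c2ccc(C)cc2)c2ccc(Br)cc12 | intermediate
12 | 3-[(Z)-1-methoxycarbonyl-3-oxo-2,3-bis(5-bromo-1-tosylindol-3-yl)prop-1-enyl]-2-methyl-1,3-oxazol-3-ium-5-olate (münchnone) | COC(=O)/C([N+]1=C(C)OC([O-])=C1)=C(\c1cn(S(=O)(=O)c2ccc(C)cc2)c2ccc(Br)cc12)C(=O)c1cn(S(=O)(=O)c2ccc(C)cc2)c2ccc(Br)cc12 | intermediate
13 | 6,7-bis(5-bromo-1-tosylindol-3-yl)-5-methoxycarbonyl-3-methyl-1-oxo-7,7a-dihydro-1H-pyrrolo[1,2-c]oxazol-4-ium-7-olate (bicyclic aldol adduct; C7 and C7a are transient centres of undefined configuration, both lost on aromatisation) | COC(=O)C1=C(c3cn(S(=O)(=O)c4ccc(C)cc4)c4ccc(Br)cc34)C([O-])(c3cn(S(=O)(=O)c4ccc(C)cc4)c4ccc(Br)cc34)C2C(=O)OC(C)=[N+]12 | intermediate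
14 | methyl 1-acetyl-3,4-bis(5-bromo-1-tosylindol-3-yl)pyrrole-2-carboxylate | COC(=O)c1n(C(C)=O)cc(-c2cn(S(=O)(=O)c3ccc(C)cc3)c3ccc(Br)cc23)c1-c1cn(S(=O)(=O)c2ccc(C)cc2)c2ccc(Br)cc12 | intermediate
15 | methyl 3,4-bis(5-bromo-1H-indol-3-yl)-1H-pyrrole-2-carboxylate | COC(=O)c1[nH]cc(-c2c[nH]c3ccc(Br)cc23)c1-c1c[nH]c2ccc(Br)cc12 | target

**Step count and risks**

Total step count: 9.
Longest linear sequence: 8 steps (3 → 4 → 5 → 6 → 8 → 10 → 11 → 14 → 15).

The three steps most likely to fail:

**Step 8.**
- Risk: acetyl transfer to the hydrogen-bonded, ester-flanked nitrogen may be too slow for the oxazolium-olate to build up.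
- Risk: intermolecular C-acetylation of the Dakin–West kind may drain the oxazolium-olate.
- Risk: addition to a ketone crowded by two large aryl groups may lag.
- Fallback: it forms the same C4–C5 bond but loses CO2 after the closure instead of during it, and it sets out from 10. The glycinate CH2 of 10 is deprotonated with Cs2CO3 in dry DMF over 4 Å MS at 60 °C. A base-induced aldol cyclodehydration of the N-(3-oxoalkenyl)glycinate type should then give 5-tert-butyl 2-methyl 3,4-bis(5-bromo-1-tosylindol-3-yl)-1H-pyrrole-2,5-dicarboxylate F1. TFA in CH2Cl2 cleaves only the tert-butyl ester to 5-methoxycarbonyl-3,4-bis(5-bromo-1-tosylindol-3-yl)-1H-pyrrole-2-carboxylic acid F2. Protodecarboxylation with Ag2CO3 (cat.) and AcOH in DMSO at 120 °C gives methyl 3,4-bis(5-bromo-1-tosylindol-3-yl)-1H-pyrrole-2-carboxylate F3. The conditions of step 9 then remove both tosyl groups, and the route is rejoined at 15.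

**Step 6.**
- Risk: the amine may be parked as the ammonium salt of the acidic enol.
- Risk: condensation at a carbon that becomes part of a tetrasubstituted alkene may stall.
- Risk: retro-Claisen loss of the oxalyl unit or aminolysis of the activated ester may take over.
- Fallback: it brings in nitrogen as the smallest possible nucleophile and makes the N1–C5 bond by alkylation, and it sets out from 8. Excess NH4OAc in refluxing MeOH should give methyl (Z)-2-amino-3,4-bis(5-bromo-1-tosylindol-3-yl)-4-oxobut-2-enoate F4. Its nitrogen is deprotonated with NaH in DMF at 0 °C and alkylated with tert-butyl bromoacetate. C-alkylation is excluded because C3 is fully substituted. The route is rejoined at 10.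

**Step 4.**
- Risk: loss of CO or ketene formation from the arylacetyl chloride under AlCl3.
- Risk: slow attack by an indole deactivated by both bromine and the sulfonyl group.
- Fallback: it reverses the polarity of the bond formation, sets out from 5 and 1, and returns at 6. Compound 5 with MeNHOMe·HCl and pyridine in CH2Cl2 gives 2-(5-bromo-1-tosylindol-3-yl)-N-methoxy-N-methylacetamide F5. Compound 1 with I2 and KOH in DMF gives 5-bromo-3-iodoindole F6, and NaH/TsCl in DMF gives 5-bromo-3-iodo-1-tosylindole F7. Selective iodine–magnesium exchange with iPrMgCl·LiCl in THF at −40 °C leaves the aryl bromide alone and gives (5-bromo-1-tosylindol-3-yl)magnesium chloride F8. A Weinreb ketone synthesis of F8 with F5 delivers 6.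

**Further compounds**

F1 | step 8 | 5-tert-butyl 2-methyl 3,4-bis(5-bromo-1-tosylindol-3-yl)-1H-pyrrole-2,5-dicarboxylate | COC(=O)c1[nH]c(C(=O)OC(C)(C)C)c(-c2cn(S(=O)(=O)c3ccc(C)cc3)c3ccc(Br)cc23)c1-c1cn(S(=O)(=O)c2ccc(C)cc2)c2ccc(Br)cc12
F2 | step 8 | 5-methoxycarbonyl-3,4-bis(5-bromo-1-tosylindol-3-yl)-1H-pyrrole-2-carboxylic acid | COC(=O)c1[nH]c(C(=O)O)c(-c2cn(S(=O)(=O)c3ccc(C)cc3)c3ccc(Br)cc23)c1-c1cn(S(=O)(=O)c2ccc(C)cc2)c2ccc(Br)cc12
F3 | step 8 | methyl 3,4-bis(5-bromo-1-tosylindol-3-yl)-1H-pyrrole-2-carboxylate | COC(=O)c1[nH]cc(-c2cn(S(=O)(=O)c3ccc(C)cc3)c3ccc(Br)cc23)c1-c1cn(S(=O)(=O)c2ccc(C)cc2)c2ccc(Br)cc12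
F4 | step 6 | methyl (Z)-2-amino-3,4-bis(5-bromo-1-tosylindol-3-yl)-4-oxobut-2-enoate | COC(=O)/C(N)=C(\c1cn(S(=O)(=O)c2ccc(C)cc2)c2ccc(Br)cc12)C(=O)c1cn(S(=O)(=O)c2ccc(C)cc2)c2ccc(Br)cc12
F5 | step 4 | 2-(5-bromo-1-tosylindol-3-yl)-N-methoxy-N-methylacetamide | CON(C)C(=O)Cc1cn(S(=O)(=O)c2ccc(C)cc2)c2ccc(Br)cc12
F6 | step 4 | 5-bromo-3-iodoindole | Ic1c[nH]c2ccc(Br)cc12
F7 | step 4 | 5-bromo-3-iodo-1-tosylindole | Ic1cn(S(=O)(=O)c2ccc(C)cc2)c2ccc(Br)cc12
F8 | step 4 | (5-bromo-1-tosylindol-3-yl)magnesium chloride | Cl[Mg]c1cn(S(=O)(=O)c2ccc(C)cc2)c2ccc(Br)cc12
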